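Count in minutes of contact. Substrate fed at a steady rate has, at the end of a run, spent less time in the flask than the clock shows. Call the mean of that time its age (its mean residence time), which is the time less 0.5 of the dosing time: 2.42 min for south-west and 1.25 min for north-east.

| setting | Sunday's | Wednesday's | south-west | north-west | east | south-east | north-east |
|---|---|---|---|---|---|---|---|
| substrate | 5 mM (fed, over 0.15 min) | 7.5 mM (fed, over 0.15 min) | 10 mM (fed, over 0.15 min) | 10 mM (fed, over 0.30 min) | 10 mM (fed, over 0.60 min) | 10 mM (fed, over 1.2 min) | 10 mM (fed, over 2.5 min) |
| reagent in the second phase | 9.5 mM | 9.5 mM | 9.50 mM | 9.50 mM | 9.50 mM | 9.50 mM | 9.50 mM |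
| remark | run made earlier | run made earlier |  |  |  |  |  |
| time |  |  | 2.5 min | 2.5 min | 2.5 min | 2.5 min | 2.5 min |
| volume of the second phase over the first |  |  | 1.0 | 1.0 | 1.0 | 1.0 | 1.0 |

| Sunday's: time / min | Sunday's: target / % | Wednesday's: time / min | Wednesday's: target / % |
|---|---|---|---|
| 0.417 | 9.6 | 0.417 | 9.0 |
| 0.833 | 18.6 | 0.833 | 18.0 |
| 1.33 | 25.4 | 1.33 | 24.1 |
| 1.50 | 28.3 | 1.50 | 26.3 |
| 2.00 | 33.8 | 2.00 | 31.2 |
| 2.50 | 37.5 | 2.50 | 33.9 |
| 3.00 | 39.8 | 3.00 | 37.5 |

(readings scatter by 0.5 percentage points)

- percentages count the substrate that a species holds: one side product counts as two
- in the second phase: reagent in the second phase; everything else is in the first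
- charges count per volume of the first phase; a concentration in a rate is the amount of a species over the volume of its own phase; every rate counts per litre of the first phase
- steps that have been proposed: target <-> isomer of the product; substrate + target -> side product; substrate + reagent in the reaction phase <-> target; reagent in the reaction phase <-> reagent in the second phase
- the earlier runs hold the two phases in the same ratio of volumes as the flask asked about
- "hardly changes" means that all values lie within two and a half points (for a concentration: within two and a half percent of the largest)

- amount of target at the end, in percent of the substrate charged for south-west, north-west, east, south-east, north-east, in this order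
- how that number moves from the first to the last of them (falls, then rises / hardly changes / falls all the way / rises, then falls / rises all the way)

Sunday's and Wednesday's first readings, 9.6% and 9.0%, lie close together, so you may treat the percent of target as a curve in age. Those runs were fed quickly, so their reading at 2.50 min stands for south-west, and their reading at 1.33 min stands for north-east. The charge asked for lies one equal step beyond Wednesday's, so continue the drop from Sunday's to Wednesday's once more. That gives me 30.3% for south-west and 22.8% for north-east. Age shrinks as the feed lengthens, and target climbs with age in the readings, so I expect the number to fall with each longer feed.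

The forecast gives 30.6%, 30.3%, 29.7%, 28.1% and 21.3%, a row that falls all the way, holding of the slower feed that “That gain is too small to beat the lost reaction time”.

The simulation gives 30.6%, 30.3%, 29.7%, 28.0% and 22.1%, a row that falls all the way, against my 30.3% and 22.8% at the two ends.

    target ⇌ isomer of the product (K = 0.470, k = 0.0582 s⁻¹)
    substrate + target → side product (k = 0.316 M⁻¹ s⁻¹)
    substrate + reagent in the reaction phase ⇌ target (K = 3650 M⁻¹, k = 1.30 M⁻¹ s⁻¹)
    reagent in the reaction phase ⇌ reagent in the second phase, rate k4*([reagent in the reaction phase] - [reagent in the second phase]/K4) per volume of the first phase (partition coefficient = 0.559, kL = 0.0643 s⁻¹)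

In south-west, target goes over to isomer of the product with a forward half-life of 0.20 min, short against the time of 2.5 min and shorter than the 3.7 min of its reaction with substrate. That step runs back, though: south-west ends with 30.6% target beside 14.1% isomer of the product, a ratio of isomer to target of 0.461 against the step's constant of 0.47, and with 11.0% side product. Now use age: north-east ends aged 1.25 min, and south-west at 1.25 min is aged 1.18 min. North-east then holds 64.0% substrate against south-west's 64.2%, and 22.1% target against south-west's 21.9%.

All runs were generated by integration for substances that don't exist; scatter was added.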